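## Retrosynthetic overview

1. The target is opened at the ester C–O bond between the C1 CH2O group of ring B and the (E)-2-(hydroxymethyl)acrylic acid carried by ring A; the halves are made separately, joined last and deprotected.
2. The strategy rests on ring C: in this seven-membered lactone the atoms O–CH2–C(CO2H)=CH–C5 are the O–CH=CH–C5 unit of a six-membered enol lactone with one extra carbon set between the two alkene carbons, and the carboxyl group sits on that extra carbon.
3. Ring C therefore comes from the cis-fused six-membered enol lactone of ring B by dibromocarbene addition, silver-promoted cyclopropane opening and hydride capture; the vinyl bromide left behind is carbonylated.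
4. The enol lactone comes from an alkynoic acid on ring B; ring B is formed first by an enantioselective endo Diels–Alder reaction (C4, C5, C6), and C1 is set by hydroxyl-directed epoxidation and hydride opening.
5. Ring A comes from an auxiliary-controlled endo Diels–Alder reaction (cis C3'/C4'), conversion of the acyl group into isopropyl and an oxa-Michael/Horner–Wadsworth–Emmons acrylate synthesis. Ring order: B, six-membered lactone, C by enlargement; A independently.

Key step: step 14

Assumption and locants: the pinacol boronate of step 18, the phosphonoacrylate of step 27 and both enantiomers of the imidazolidinone salt and of 4-benzyloxazolidin-2-one are taken as commercial. Ring B is numbered C1 (future carbinol carbon) to C6 (future lactone α-carbon) with isopropyl on C4; β is the face of ring B carrying the C5 and C6 carbon substituents (isopropyl is α). Ring A is numbered C1' (CH2O-bearing alkene carbon), C2', C3' (side-chain carbon), C4' (isopropyl carbon).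

## Route

Step 1
Reactants: 1 but-2-yne-1,4-diol
Product: 2 1,4-bis[(4-methoxybenzyl)oxy]but-2-yne
Conditions: NaH, 4-methoxybenzyl chloride, Bu4NI (cat.), THF/DMF, 0 °C → rt
Reagents that add atoms: 4-methoxybenzyl chloride, COc1ccc(CCl)cc1
Why: Double Williamson etherification of the two primary alkoxides should give a bis-ether (PMB = 4-methoxybenzyl) that tolerates tin, palladium and aqueous acid.

Step 2
Reactants: 2 1,4-bis[(4-methoxybenzyl)oxy]but-2-yne
Product: 3 (E)-1,4-bis[(4-methoxybenzyl)oxy]-2-(tributylstannyl)but-2-ene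
Conditions: Bu3SnH, PdCl2(PPh3)2 (2 mol%), THF, rt
Reagents that add atoms: tributyltin hydride, CCCC[SnH](CCCC)CCCC
Why: Palladium-catalysed hydrostannation adds H and Sn syn across the symmetrical alkyne, so no regiochemical question arises and the alkene geometry is fixed.

Step 3
Reactants: 3 (E)-1,4-bis[(4-methoxybenzyl)oxy]-2-(tributylstannyl)but-2-ene; 4 vinyl bromide
Product: 5 (Z)-1,4-bis[(4-methoxybenzyl)oxy]-2-vinylbut-2-ene (a buta-1,3-diene whose terminal CH2OPMB group is trans to the vinyl group)
Conditions: Pd(PPh3)4 (5 mol%), CuI (10 mol%), CsF, DMF, 45 °C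
Reagents that add atoms: none
Why: Stille coupling proceeds with retention at the stannylated carbon (copper and fluoride accelerating the α-substituted stannane) and places the terminal substituent of the diene in the outside position needed for a cis adduct.

Step 4
Reactants: 5 (Z)-1,4-bis[(4-methoxybenzyl)oxy]-2-vinylbut-2-ene; 6 (E)-4-methylpent-2-enal
Product: 7 (1S,2S,6S)-6-isopropyl-2,3-bis{[(4-methoxybenzyl)oxy]methyl}cyclohex-3-ene-1-carbaldehyde (ring B locants: C5 formyl β, C6 CH2OPMB β, C4 isopropyl α, C1=C2 alkene)
Conditions: (5R)-5-benzyl-2,2,3-trimethylimidazolidin-4-one hydrochloride (20 mol%), 6 (3 equiv), MeCN/H2O (95:5), 0 °C → rt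
Reagents that add atoms: none
Why: In this iminium-catalysed endo Diels–Alder reaction the hindered β-carbon of the enal bonds to the unsubstituted diene terminus, the E-enal fixes isopropyl trans to formyl, the endo transition state places formyl cis to the C6 CH2OPMB group, and the benzyl group of the (5R)-catalyst shields the Si face of the α-carbon so that the diene adds to its Re face, which sets C4, C5 and C6.

Step 5
Reactants: 7 (1S,2S,6S)-6-isopropyl-2,3-bis{[(4-methoxybenzyl)oxy]methyl}cyclohex-3-ene-1-carbaldehyde
Product: 8 5β-ethynyl-4α-isopropyl-1,6β-bis{[(4-methoxybenzyl)oxy]methyl}cyclohex-1-ene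
Conditions: dimethyl (1-diazo-2-oxopropyl)phosphonate, K2CO3, MeOH, 0 °C → rt
Reagents that add atoms: dimethyl (1-diazo-2-oxopropyl)phosphonate, COP(=O)(OC)C(=[N+]=[N-])C(C)=O
Why: Ohira–Bestmann homologation turns the aldehyde into a terminal alkyne, a one-carbon-extended aldehyde surrogate inert to the later oxidising, reducing and acidic steps, and C5 should not epimerise because its substituent is already equatorial and trans to isopropyl.

Step 6
Reactants: 8 5β-ethynyl-4α-isopropyl-1,6β-bis{[(4-methoxybenzyl)oxy]methyl}cyclohex-1-ene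
Product: 9 (5β-ethynyl-4α-isopropylcyclohex-1-ene-1,6β-diyl)dimethanol
Conditions: DDQ, CH2Cl2/pH 7 buffer, 0 °C
Reagents that add atoms: none
Why: Oxidative cleavage of both 4-methoxybenzyl ethers (hydride abstraction, then hydrolysis) frees the allylic and homoallylic alcohols without touching the alkyne or the ring alkene.

Step 7
Reactants: 9 (5β-ethynyl-4α-isopropylcyclohex-1-ene-1,6β-diyl)dimethanol
Product: 10 (1β,2β-epoxy-5β-ethynyl-4α-isopropylcyclohexane-1,6β-diyl)dimethanol
Conditions: VO(acac)2 (5 mol%), t-BuOOH, CH2Cl2, 0 °C → rt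
Reagents that add atoms: tert-butyl hydroperoxide, CC(C)(C)OO
Why: In this hydroxyl-directed vanadium-catalysed epoxidation the peroxide is delivered from vanadium bound to the homoallylic C6 CH2OH (and the allylic C1 CH2OH), hence to the β-face of C1=C2, which sets the C1–O stereocentre cis to the C6 substituent.

Step 8
Reactants: 10 (1β,2β-epoxy-5β-ethynyl-4α-isopropylcyclohexane-1,6β-diyl)dimethanol
Product: 11 5β-ethynyl-1α,6β-bis(hydroxymethyl)-4α-isopropylcyclohexan-1β-ol
Conditions: LiAlH4, THF, 0 °C → rt
Reagents that add atoms: none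
Why: SN2 opening of the trisubstituted epoxide by hydride at the secondary carbon C2 (the fully substituted C1 is not attacked) leaves the C1–O bond intact, so the tertiary alcohol keeps the β-configuration set in step 7.

Step 9
Reactants: 11 5β-ethynyl-1α,6β-bis(hydroxymethyl)-4α-isopropylcyclohexan-1β-ol
Product: 12 spiro-acetonide of 11 (1,3-dioxolane across the C1 OH and the C1 CH2OH; C6 β-CH2OH free)
Conditions: Me2C(OMe)2, PPTS (cat.), acetone, rt
Reagents that add atoms: 2,2-dimethoxypropane, COC(C)(C)OC
Why: Acid-catalysed acetalisation under equilibrium control selects the five-membered dioxolane of the 1,2-diol over six- or seven-membered alternatives and leaves the C6 CH2OH free.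

Step 10
Reactants: 12 spiro-acetonide alcohol
Product: 13 acetonide-protected 5β-ethynyl-4α-isopropylcyclohexane-6β-carboxylic acid
Conditions: TEMPO (cat.), PhI(OAc)2, MeCN/H2O, rt
Reagents that add atoms: water, O
Why: Oxoammonium (TEMPO) oxidation takes the primary alcohol through the aldehyde hydrate to the acid under near-neutral conditions that spare the acetonide, the alkyne and the α-stereocentre C6.

Step 11
Reactants: 13 acetonide-protected alkynoic acid
Product: 15 aldehyde acid (C5 β-CH2CHO and C6 β-CO2H; in equilibrium with its cyclic hydroxy lactone), via alkenylborane 14 (not isolated)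
Conditions: Cy2BH (3 equiv), THF, 0 °C → rt; then H2O2, pH 7 phosphate buffer, 0 °C
Reagents that add atoms: hydrogen peroxide, OO
Why: Anti-Markovnikov hydroboration of the terminal alkyne with a hindered dialkylborane (one equivalent is consumed by the acid as an acyloxyborane, which is not reduced) and buffered oxidation of the alkenylborane give the C5 CH2CHO arm.

Step 12
Reactants: 15 aldehyde acid
Product: 16 cis-fused six-membered enol lactone of ring B (C5–CH=CH–O–C(=O)–C6; C1 diol as spiro-acetonide)
Conditions: TsOH·H2O (cat.), PhMe, reflux, Dean–Stark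
Reagents that add atoms: none
Why: In this acid-catalysed dehydrative enol lactonisation the δ-aldehydo acid closes to its cyclic hydroxy lactone and loses water azeotropically, without touching C5 or C6, while the anhydrous medium keeps the acetonide.

Step 13
Reactants: 17 bromoform; 18 phenylmercury chloride
Product: 19 phenyl(tribromomethyl)mercury, PhHgCBr3
Conditions: KOt-Bu, PhH, 0–5 °C
Reagents that add atoms: none
Why: tert-Butoxide deprotonates bromoform and the tribromomethyl anion displaces chloride on mercury faster than it loses bromide, which gives a reagent that releases dibromocarbene without base.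

Step 14
Reactants: 16 cis-fused six-membered enol lactone; 19 phenyl(tribromomethyl)mercury
Product: 21 ring-expanded seven-membered bromo lactone (C5–CH=C(Br)–CH2–O–C(=O)–C6; spiro-acetonide retained), via dibromocyclopropane 20 (not isolated)
Conditions: 19 (1.5 equiv), PhH, 80 °C; filter, concentrate; then Et3SiH (5 equiv), AgBF4 (1.5 equiv, added last), CH2Cl2, −40 → 0 °C, dark
Reagents that add atoms: none
Why: Proposed new method: thermolysis of 19 releases dibromocarbene under neutral conditions (the enol lactone would not survive bromoform with alkoxide or hydroxide), and the electrophilic carbene adds to the O–CH=CH bond of 16 to give the fused dibromocyclopropane 20, in which the carbene carbon is bonded to both former alkene carbons. Silver cation then removes the endo bromide while the shared cyclopropane bond opens in a disrotatory two-electron electrocyclic sense, so the six-membered lactone becomes a seven-membered ring carrying a 2-bromoallyl cation whose oxygen-bearing terminus is an acyloxycarbenium ion; ring C thus arises by enlargement of the existing lactone through one-carbon insertion and not by a new cyclisation. Triethylsilane transfers hydride to this cation to give the O–CH2 group, the ring alkene next to C5 and the vinyl bromide. The closest known chemistry is dihalocarbene cyclopropanation of cyclic enol ethers and enol acetates followed by silver-promoted ring expansion with capture by alcohols, water or carboxylates, together with silane reduction of oxocarbenium ions; the enol lactone substrate and the hydride capture are the untested elements. No stereocentre is made or disturbed, because the two cyclopropane centres of 20 vanish on opening and the face of carbene attack is therefore irrelevant. The step needs hydride capture at the oxygen-bearing terminus rather than at the carbon attached to C5, which is expected because that terminus holds more of the positive charge and is an unhindered CH while the other is flanked by C5 and the isopropyl-bearing C4, and the silver salt is added last at low temperature to substrate and excess silane so that bromide abstraction outruns reduction of silver by the silane.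

Step 15
Reactants: 21 ring-expanded bromo lactone
Product: 22 2-(trimethylsilyl)ethyl ester of the ring C acid (C5–CH=C(CO2CH2CH2SiMe3)–CH2–O–C(=O)–C6; spiro-acetonide retained)
Conditions: Pd(PPh3)4 (5 mol%), CO (1 atm), Me3SiCH2CH2OH, i-Pr2NEt, DMF, 60 °C
Reagents that add atoms: carbon monoxide, [C-]#[O+]; 2-(trimethylsilyl)ethanol, C[Si](C)(C)CCO
Why: In this palladium-catalysed alkoxycarbonylation, oxidative addition of zerovalent palladium to the vinyl C–Br bond, CO insertion and alcoholysis of the acylpalladium install the protected carboxyl group on the inserted carbon.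

Step 16
Reactants: 22 2-(trimethylsilyl)ethyl ester acetonide
Product: 23 ring B/C diol (C1 β-OH and C1 α-CH2OH free; 2-(trimethylsilyl)ethyl ester and lactone intact)
Conditions: AcOH/H2O/THF, 40 °C
Reagents that add atoms: none
Why: Mild acid hydrolysis removes the dioxolane without cleaving the silylethyl ester or the lactone, and the liberated CH2OH is axial and anti to the axial lactone carbonyl on C6, so translactonisation to a trans-fused γ-lactone is geometrically disfavoured.

Step 17
Reactants: 24 2-bromoprop-2-en-1-ol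
Product: 25 [(2-bromoallyl)oxy](tert-butyl)diphenylsilane
Conditions: TBDPSCl, imidazole, CH2Cl2, rt
Reagents that add atoms: tert-butyldiphenylsilyl chloride, CC(C)(C)[Si](Cl)(c1ccccc1)c1ccccc1
Why: Silylation of the primary alcohol gives a robust ether (TBDPS = tert-butyldiphenylsilyl) that survives Lewis acid, Grignard, radical and basic steps.

Step 18
Reactants: 25 [(2-bromoallyl)oxy](tert-butyl)diphenylsilane; 26 (E)-tert-butyldimethyl{[3-(4,4,5,5-tetramethyl-1,3,2-dioxaborolan-2-yl)allyl]oxy}silane
Product: 27 (E)-5-[(tert-butyldimethylsilyl)oxy]-2-{[(tert-butyldiphenylsilyl)oxy]methyl}penta-1,3-diene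
Conditions: PdCl2(dppf) (3 mol%), K3PO4, THF/H2O, 60 °C
Reagents that add atoms: none
Why: Suzuki–Miyaura coupling of the vinyl bromide with the (E)-alkenylboronate proceeds with retention and gives the 1,3-disubstituted diene with its terminal substituent outside (TBS = tert-butyldimethylsilyl).

Step 19
Reactants: 28 (R)-4-benzyloxazolidin-2-one; 29 acryloyl chloride
Product: 30 (R)-3-acryloyl-4-benzyloxazolidin-2-one
Conditions: MeMgBr, THF, −78 °C; then 29, −78 → 0 °C
Reagents that add atoms: none
Why: N-Acylation of the bromomagnesium salt of the oxazolidinone at low temperature gives the acrylimide while limiting polymerisation.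

Step 20
Reactants: 27 (E)-5-[(tert-butyldimethylsilyl)oxy]-2-{[(tert-butyldiphenylsilyl)oxy]methyl}penta-1,3-diene; 30 (R)-3-acryloyl-4-benzyloxazolidin-2-one
Product: 31 (R)-4-benzyl-3-{[(1S,2R)-2-{[(tert-butyldimethylsilyl)oxy]methyl}-4-{[(tert-butyldiphenylsilyl)oxy]methyl}cyclohex-3-en-1-yl]carbonyl}oxazolidin-2-one (ring A: C3' CH2OTBS and C4' acyl cis)
Conditions: Et2AlCl (1.4 equiv), CH2Cl2, −78 °C
Reagents that add atoms: none
Why: In this auxiliary-controlled Lewis-acid Diels–Alder reaction of the aluminium-chelated s-cis acrylimide the α-carbon bonds to the substituted diene terminus (ortho to the 1-substituent, para to the 3-substituent), the endo transition state makes the acyl group cis to the C3' substituent, and the diene approaches the face opposite the benzyl group (Re face of the α-carbon), which sets C3' and C4'.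

Step 21
Reactants: 31 Diels–Alder imide
Product: 32 benzyl cis-2-{[(tert-butyldimethylsilyl)oxy]methyl}-4-{[(tert-butyldiphenylsilyl)oxy]methyl}cyclohex-3-ene-1-carboxylate
Conditions: BnOH, n-BuLi, THF, −20 → 0 °C
Reagents that add atoms: benzyl alcohol, OCc1ccccc1
Why: Lithium benzyloxide attacks the exocyclic imide carbonyl (acyl transfer) and releases the auxiliary without epimerising C4'.

Step 22
Reactants: 32 benzyl ester
Product: 33 2-[cis-2-{[(tert-butyldimethylsilyl)oxy]methyl}-4-{[(tert-butyldiphenylsilyl)oxy]methyl}cyclohex-3-en-1-yl]propan-2-ol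
Conditions: MeMgBr, CeCl3, THF, −78 → 0 °C
Reagents that add atoms: methylmagnesium bromide, C[Mg]Br
Why: Double Grignard addition to the ester, with CeCl3 to suppress enolisation of the intermediate methyl ketone, gives the tertiary carbinol that holds the isopropyl carbon skeleton.

Step 23
Reactants: 33 tertiary alcohol
Product: 34 methyl oxalate of 33
Conditions: ClCOCO2Me, pyridine, DMAP (cat.), CH2Cl2, 0 °C → rt
Reagents that add atoms: methyl chlorooxoacetate, COC(=O)C(=O)Cl
Why: DMAP-catalysed acylation of the tertiary alcohol with the reactive oxalyl chloride half-ester provides a radical-cleavable ester.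

Step 24
Reactants: 34 tertiary methyl oxalate
Product: 35 cis-3'-{[(tert-butyldimethylsilyl)oxy]methyl}-1'-{[(tert-butyldiphenylsilyl)oxy]methyl}-4'-isopropylcyclohex-1'-ene
Conditions: Bu3SnH, AIBN, PhMe, 110 °C
Reagents that add atoms: none
Why: Barton–McCombie-type radical deoxygenation of the tertiary alkyl oxalate gives an exocyclic tertiary radical that is reduced by the tin hydride, so the adjacent stereocentre C4' is not involved.

Step 25
Reactants: 35 bis-silyl ether
Product: 36 [cis-3-{[(tert-butyldiphenylsilyl)oxy]methyl}-6-isopropylcyclohex-2-en-1-yl]methanol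
Conditions: CSA (cat.), MeOH/CH2Cl2, 0 °C
Reagents that add atoms: none
Why: Acid-catalysed methanolysis removes the less hindered primary TBS ether and leaves the bulkier TBDPS ether.

Step 26
Reactants: 36 primary alcohol
Product: 37 cis-3-{[(tert-butyldiphenylsilyl)oxy]methyl}-6-isopropylcyclohex-2-ene-1-carbaldehyde
Conditions: Dess–Martin periodinane, NaHCO3, CH2Cl2, 0 °C
Reagents that add atoms: none
Why: Buffered Dess–Martin oxidation gives the β,γ-unsaturated aldehyde without base, to be used at once so that C3' does not epimerise and the alkene does not migrate.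

Step 27
Reactants: 37 β,γ-unsaturated aldehyde; 38 ethyl 2-(diethoxyphosphoryl)acrylate
Product: 40 ethyl (E)-3-[(1S,6R)-3-{[(tert-butyldiphenylsilyl)oxy]methyl}-6-isopropylcyclohex-2-en-1-yl]-2-{[(4-methoxybenzyl)oxy]methyl}acrylate, via phosphonate carbanion 39 (not isolated)
Conditions: 4-methoxybenzyl alcohol, NaH, THF, 0 °C, then 38; then 37, −78 → 0 °C
Reagents that add atoms: 4-methoxybenzyl alcohol, COc1ccc(CO)cc1
Why: Oxa-Michael addition of the alkoxide to the vinylphosphonate gives a stabilised phosphonate carbanion whose Horner–Wadsworth–Emmons reaction with the α-branched aldehyde should give the enoate with the ring trans to the ester (E), the weakly basic anion limiting epimerisation at C3'.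

Step 28
Reactants: 40 ethyl enoate
Product: 41 (E)-3-[(1S,6R)-3-{[(tert-butyldiphenylsilyl)oxy]methyl}-6-isopropylcyclohex-2-en-1-yl]-2-{[(4-methoxybenzyl)oxy]methyl}acrylic acid
Conditions: LiOH, THF/MeOH/H2O, rt; then aq. HCl to pH 4
Reagents that add atoms: lithium hydroxide, [Li+].[OH-]
Why: Saponification of the ethyl ester leaves the silyl and benzyl ethers and the alkene geometry unchanged.

Step 29
Reactants: 23 ring B/C diol; 41 protected ring A acid
Product: 42 fully protected ester (ring A acid on the C1 CH2O group of ring B)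
Conditions: 2-methyl-6-nitrobenzoic anhydride, DMAP, Et3N, CH2Cl2, rt
Reagents that add atoms: none
Why: Mixed-anhydride esterification with DMAP-catalysed acyl transfer acylates the primary alcohol selectively, the tertiary hydroxyl being unreactive.

Step 30
Reactants: 42 fully protected ester
Product: 43 ester with free acrylate CH2OH (TBDPS ether and silylethyl ester retained)
Conditions: DDQ, CH2Cl2/pH 7 buffer, 0 °C
Reagents that add atoms: none
Why: Oxidative cleavage of the 4-methoxybenzyl ether frees the acrylate CH2OH while silyl ether, silylethyl ester, lactone and alkenes are inert under buffered conditions.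

Step 31
Reactants: 43 mono-deprotected ester
Product: 44 target CNP0361406.7
Conditions: Bu4NF, AcOH, THF, 0 °C → rt
Reagents that add atoms: none
Why: Fluoride cleaves the silyl ether and triggers β-elimination of the 2-(trimethylsilyl)ethyl ester to release the carboxylic acid, acetic acid buffering the medium so that the esters and the lactone survive.

## Compound list

1 | but-2-yne-1,4-diol | OCC#CCO | starting material
2 | 1,4-bis[(4-methoxybenzyl)oxy]but-2-yne | COc1ccc(COCC#CCOCc2ccc(OC)cc2)cc1 | intermediate
3 | (E)-1,4-bis[(4-methoxybenzyl)oxy]-2-(tributylstannyl)but-2-ene | CCCC[Sn](CCCC)(CCCC)/C(COCc1ccc(OC)cc1)=C/COCc1ccc(OC)cc1 | intermediate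
4 | vinyl bromide | C=CBr | starting material
5 | (Z)-1,4-bis[(4-methoxybenzyl)oxy]-2-vinylbut-2-ene | C=C/C(COCc1ccc(OC)cc1)=C/COCc1ccc(OC)cc1 | intermediate
6 | (E)-4-methylpent-2-enal | CC(C)/C=C/C=O | starting material
7 | (1S,2S,6S)-6-isopropyl-2,3-bis{[(4-methoxybenzyl)oxy]methyl}cyclohex-3-ene-1-carbaldehyde | COc1ccc(COCC2=CC[C@@H](C(C)C)[C@H](C=O)[C@@H]2COCc2ccc(OC)cc2)cc1 | intermediate
8 | 5β-ethynyl-4α-isopropyl-1,6β-bis{[(4-methoxybenzyl)oxy]methyl}cyclohex-1-ene | COc1ccc(COCC2=CC[C@@H](C(C)C)[C@H](C#C)[C@@H]2COCc2ccc(OC)cc2)cc1 | intermediate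
9 | (5β-ethynyl-4α-isopropylcyclohex-1-ene-1,6β-diyl)dimethanol | OCC1=CC[C@@H](C(C)C)[C@H](C#C)[C@@H]1CO | intermediate
10 | (1β,2β-epoxy-5β-ethynyl-4α-isopropylcyclohexane-1,6β-diyl)dimethanol | OC[C@]12O[C@@H]2C[C@@H](C(C)C)[C@H](C#C)[C@@H]1CO | intermediate
11 | 5β-ethynyl-1α,6β-bis(hydroxymethyl)-4α-isopropylcyclohexan-1β-ol | OC[C@@]1(O)CC[C@@H](C(C)C)[C@H](C#C)[C@@H]1CO | intermediate
12 | spiro-acetonide of 11 with free C6 β-CH2OH | CC1(C)OC[C@@]2(O1)CC[C@@H](C(C)C)[C@H](C#C)[C@@H]2CO | intermediate
13 | acetonide-protected 5β-ethynyl-4α-isopropylcyclohexane-6β-carboxylic acid | CC1(C)OC[C@@]2(O1)CC[C@@H](C(C)C)[C@H](C#C)[C@@H]2C(=O)O | intermediate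
14 | (E)-alkenyl(dicyclohexyl)borane with the acid as dicyclohexylboryl carboxylate | CC1(C)OC[C@@]2(O1)CC[C@@H](C(C)C)[C@H](/C=C/B(C1CCCCC1)C1CCCCC1)[C@@H]2C(=O)OB(C1CCCCC1)C1CCCCC1 | intermediate (not isolated)
15 | aldehyde acid (C5 β-CH2CHO, C6 β-CO2H, acetonide) | CC1(C)OC[C@@]2(O1)CC[C@@H](C(C)C)[C@H](CC=O)[C@@H]2C(=O)O | intermediate
16 | cis-fused six-membered enol lactone of ring B, diol as spiro-acetonide | CC1(C)OC[C@@]2(O1)CC[C@@H](C(C)C)[C@@H]3C=COC(=O)[C@@H]32 | intermediate
17 | bromoform | BrC(Br)Br | starting material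
18 | phenylmercury chloride | Cl[Hg]c1ccccc1 | starting material
19 | phenyl(tribromomethyl)mercury | BrC(Br)(Br)[Hg]c1ccccc1 | intermediate
20 | dibromocyclopropane fused to the lactone (drawn as the adduct on the convex face; the other face isomer would open to the same cation) | CC1(C)OC[C@@]2(O1)CC[C@@H](C(C)C)[C@@H]3[C@@H]4[C@H](OC(=O)[C@@H]32)C4(Br)Br | intermediate (not isolated)
21 | ring-expanded seven-membered bromo lactone, diol as spiro-acetonide | CC1(C)OC[C@@]2(O1)CC[C@@H](C(C)C)[C@@H]3C=C(Br)COC(=O)[C@@H]32 | intermediate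
22 | 2-(trimethylsilyl)ethyl ester of the ring C acid, diol as spiro-acetonide | CC1(C)OC[C@@]2(O1)CC[C@@H](C(C)C)[C@@H]3C=C(C(=O)OCC[Si](C)(C)C)COC(=O)[C@@H]32 | intermediate
23 | ring B/C diol with 2-(trimethylsilyl)ethyl ester | OC[C@@]1(O)CC[C@@H](C(C)C)[C@@H]2C=C(C(=O)OCC[Si](C)(C)C)COC(=O)[C@@H]21 | intermediate
24 | 2-bromoprop-2-en-1-ol | C=C(Br)CO | starting material
25 | [(2-bromoallyl)oxy](tert-butyl)diphenylsilane | C=C(Br)CO[Si](c1ccccc1)(c1ccccc1)C(C)(C)C | intermediate
26 | (E)-tert-butyldimethyl{[3-(4,4,5,5-tetramethyl-1,3,2-dioxaborolan-2-yl)allyl]oxy}silane | CC(C)(C)[Si](C)(C)OC/C=C/B1OC(C)(C)C(C)(C)O1 | starting material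
27 | (E)-5-[(tert-butyldimethylsilyl)oxy]-2-{[(tert-butyldiphenylsilyl)oxy]methyl}penta-1,3-diene | C=C(CO[Si](c1ccccc1)(c1ccccc1)C(C)(C)C)/C=C/CO[Si](C)(C)C(C)(C)C | intermediate
28 | (R)-4-benzyloxazolidin-2-one | O=C1N[C@H](Cc2ccccc2)CO1 | starting material
29 | acryloyl chloride | C=CC(=O)Cl | starting material
30 | (R)-3-acryloyl-4-benzyloxazolidin-2-one | C=CC(=O)N1C(=O)OC[C@H]1Cc1ccccc1 | intermediate
31 | (R)-4-benzyl-3-{[(1S,2R)-2-{[(tert-butyldimethylsilyl)oxy]methyl}-4-{[(tert-butyldiphenylsilyl)oxy]methyl}cyclohex-3-en-1-yl]carbonyl}oxazolidin-2-one | O=C([C@H]1CCC(CO[Si](c2ccccc2)(c2ccccc2)C(C)(C)C)=C[C@H]1CO[Si](C)(C)C(C)(C)C)N1C(=O)OC[C@H]1Cc1ccccc1 | intermediate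
32 | benzyl cis-2-{[(tert-butyldimethylsilyl)oxy]methyl}-4-{[(tert-butyldiphenylsilyl)oxy]methyl}cyclohex-3-ene-1-carboxylate (configuration as in 31) | O=C(OCc1ccccc1)[C@H]1CCC(CO[Si](c2ccccc2)(c2ccccc2)C(C)(C)C)=C[C@H]1CO[Si](C)(C)C(C)(C)C | intermediate
33 | 2-[cis-2-{[(tert-butyldimethylsilyl)oxy]methyl}-4-{[(tert-butyldiphenylsilyl)oxy]methyl}cyclohex-3-en-1-yl]propan-2-ol | CC(C)(O)[C@H]1CCC(CO[Si](c2ccccc2)(c2ccccc2)C(C)(C)C)=C[C@H]1CO[Si](C)(C)C(C)(C)C | intermediate
34 | methyl oxalate of 33 | COC(=O)C(=O)OC(C)(C)[C@H]1CCC(CO[Si](c2ccccc2)(c2ccccc2)C(C)(C)C)=C[C@H]1CO[Si](C)(C)C(C)(C)C | intermediate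
35 | cis-3'-{[(tert-butyldimethylsilyl)oxy]methyl}-1'-{[(tert-butyldiphenylsilyl)oxy]methyl}-4'-isopropylcyclohex-1'-ene | CC(C)[C@H]1CCC(CO[Si](c2ccccc2)(c2ccccc2)C(C)(C)C)=C[C@H]1CO[Si](C)(C)C(C)(C)C | intermediate
36 | [cis-3-{[(tert-butyldiphenylsilyl)oxy]methyl}-6-isopropylcyclohex-2-en-1-yl]methanol | CC(C)[C@H]1CCC(CO[Si](c2ccccc2)(c2ccccc2)C(C)(C)C)=C[C@H]1CO | intermediate
37 | cis-3-{[(tert-butyldiphenylsilyl)oxy]methyl}-6-isopropylcyclohex-2-ene-1-carbaldehyde | CC(C)[C@H]1CCC(CO[Si](c2ccccc2)(c2ccccc2)C(C)(C)C)=C[C@H]1C=O | intermediate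
38 | ethyl 2-(diethoxyphosphoryl)acrylate | C=C(C(=O)OCC)P(=O)(OCC)OCC | starting material
39 | sodium salt of ethyl 2-(diethoxyphosphoryl)-3-[(4-methoxybenzyl)oxy]propanoate (phosphonate carbanion) | CCOC(=O)[C-](COCc1ccc(OC)cc1)P(=O)(OCC)OCC.[Na+] | intermediate (not isolated)
40 | ethyl (E)-3-[(1S,6R)-3-{[(tert-butyldiphenylsilyl)oxy]methyl}-6-isopropylcyclohex-2-en-1-yl]-2-{[(4-methoxybenzyl)oxy]methyl}acrylate | CC(C)[C@H]1CCC(CO[Si](c2ccccc2)(c2ccccc2)C(C)(C)C)=C[C@H]1/C=C(\COCc1ccc(OC)cc1)C(=O)OCC | intermediate
41 | (E)-3-[(1S,6R)-3-{[(tert-butyldiphenylsilyl)oxy]methyl}-6-isopropylcyclohex-2-en-1-yl]-2-{[(4-methoxybenzyl)oxy]methyl}acrylic acid | CC(C)[C@H]1CCC(CO[Si](c2ccccc2)(c2ccccc2)C(C)(C)C)=C[C@H]1/C=C(\COCc1ccc(OC)cc1)C(=O)O | intermediate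
42 | fully protected ester of 41 with the C1 CH2OH of 23 | CC(C)[C@H]1CCC(CO[Si](c2ccccc2)(c2ccccc2)C(C)(C)C)=C[C@H]1/C=C(\COCc1ccc(OC)cc1)C(=O)OC[C@@]1(O)CC[C@@H](C(C)C)[C@@H]2C=C(C(=O)OCC[Si](C)(C)C)COC(=O)[C@@H]21 | intermediate
43 | ester with free acrylate CH2OH, TBDPS ether and 2-(trimethylsilyl)ethyl ester retained | CC(C)[C@H]1CCC(CO[Si](c2ccccc2)(c2ccccc2)C(C)(C)C)=C[C@H]1/C=C(\CO)C(=O)OC[C@@]1(O)CC[C@@H](C(C)C)[C@@H]2C=C(C(=O)OCC[Si](C)(C)C)COC(=O)[C@@H]21 | intermediate
44 | CNP0361406.7 | CC(C)[C@H]1CCC(CO)=C[C@H]1/C=C(\CO)C(=O)OC[C@@]1(O)CC[C@@H](C(C)C)[C@@H]2C=C(C(=O)O)COC(=O)[C@@H]21 | target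

## Step count and risks

Total: 31 steps. Longest linear sequence: 18 steps (steps 1–12, 14–16, 29–31).

**Step 14.** Several processes may fail:
- carbene transfer to the acyloxy-substituted alkene may be slow;
- hydride may be delivered to the allyl terminus next to C5, giving the isomeric seven-membered enol lactone;
- the silane may reduce the silver salt before ionisation;
- the Lewis-acidic fluoride by-products may cleave the acetonide.

Fallback, from 16 back to 21: carbene transfer from 19 would still give 20, since dihalocarbene addition to enol esters is known. Crude 20 would then be solvolysed with AgNO3 in aqueous acetone buffered with 2,6-lutidine. Water captures the ring-expanded cation at the acyloxy terminus and the hemiacylal collapses irreversibly to the ring-opened (E)-2-bromo enal acid F1. NaBH4/CeCl3·7H2O in MeOH at −40 °C (Luche reduction) would give the (E)-2-bromoallylic alcohol acid F2. Yamaguchi lactonisation (2,4,6-trichlorobenzoyl chloride, Et3N, then DMAP, PhMe, high dilution) would close the seven-membered ring and rejoin the route at 21; ring C is then closed by lactonisation instead of by hydride capture.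

**Step 15.** Zerovalent palladium may ionise the allylic C–O bond of the lactone (π-allyl formation, leading to an isomeric five-membered lactone or decomposition) in competition with oxidative addition to the C–Br bond.

Fallback, from 21 back to 22: the lactone would be opened with LiOH in THF/H2O at 0 °C to the hydroxy acid F2, which has no allylic ester. The same alkoxycarbonylation (Pd(PPh3)4, CO, Me3SiCH2CH2OH, i-Pr2NEt, DMF) on F2 would give the 2-(trimethylsilyl)ethyl (E)-2-(hydroxymethyl)acrylate acid F3. Yamaguchi lactonisation of F3 would rejoin the route at 22.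

**Step 4.** The β-branched enal may react too slowly with the 1,2-disubstituted diene, and endo or facial selectivity may erode during long reaction times.

Fallback, from 5 back to 7: the dienophile would be (R)-4-benzyl-3-[(E)-4-methylpent-2-enoyl]oxazolidin-2-one F4, made from (E)-4-methylpent-2-enoic acid, pivaloyl chloride, Et3N, LiCl and 28. With Et2AlCl in CH2Cl2 at −40 °C the chelated s-cis imide should add 5 endo on the face away from the benzyl group (Re face of the α-carbon) to give the imide adduct F5. LiBH4 in THF/MeOH would release 28 and give the C5 primary alcohol F6, and Dess–Martin oxidation would rejoin the route at 7.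

## Further compounds

F1 | step 14 | (E)-2-bromo enal acid (C5 β-CH=C(Br)CHO with ring trans to Br, C6 β-CO2H, acetonide) | CC1(C)OC[C@@]2(O1)CC[C@@H](C(C)C)[C@H](/C=C(/Br)C=O)[C@@H]2C(=O)O
F2 | step 14 | (E)-2-bromoallylic alcohol acid (C5 β-CH=C(Br)CH2OH, C6 β-CO2H, acetonide) | CC1(C)OC[C@@]2(O1)CC[C@@H](C(C)C)[C@H](/C=C(/Br)CO)[C@@H]2C(=O)O
F3 | step 15 | 2-(trimethylsilyl)ethyl (E)-2-(hydroxymethyl)acrylate acid (C6 β-CO2H, acetonide) | CC1(C)OC[C@@]2(O1)CC[C@@H](C(C)C)[C@H](/C=C(/C(=O)OCC[Si](C)(C)C)CO)[C@@H]2C(=O)O
F4 | step 4 | (R)-4-benzyl-3-[(E)-4-methylpent-2-enoyl]oxazolidin-2-one | CC(C)/C=C/C(=O)N1C(=O)OC[C@H]1Cc1ccccc1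
F5 | step 4 | imide adduct (C5 β-acyl oxazolidinone, otherwise as 7) | COc1ccc(COCC2=CC[C@@H](C(C)C)[C@H](C(=O)N3C(=O)OC[C@H]3Cc3ccccc3)[C@@H]2COCc2ccc(OC)cc2)cc1
F6 | step 4 | C5 β-hydroxymethyl compound (otherwise as 7) | COc1ccc(COCC2=CC[C@@H](C(C)C)[C@H](CO)[C@@H]2COCc2ccc(OC)cc2)cc1
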